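The numbers in the tables were generated by integration with constants of no real substance; noise was put on by code.

| setting | birch | south-west | north | south | north-east | west |
|---|---|---|---|---|---|---|
| X | 0.022 M | 0.020 M | 0.020 M | 0.020 M | 0.010 M | 0.040 M |
| Z | 0.050 M (fed, over 50 min) | 0.150 M (fed, over 50 min) | 0.0800 M (fed, over 50 min) | 0.0500 M (fed, over 50 min) | 0.0250 M (fed, over 100 min) | 0.0500 M (fed, over 100 min) |
| remark | run made earlier |  |  |  |  |  |
| time |  | 8.0 h | 8.0 h | 8.0 h | 8.0 h | 8.0 h |

- birch (time / h: D / %, E / %): 0.417: 2.7, 0.2; 0.667: 8.4, 0.6; 1.00: 13.8, 2.3; 2.00: 20.1, 11.2; 3.00: 18.0, 20.2; 5.00: 15.1, 30.4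

(scatter of a reading: 1 percentage point)

- percentages count the X that a species holds: one J counts as two
- the numbers in the tables scatter by 1 percentage point (one standard deviation)
- reactions considered so far: Z + E <-> G; X + Z -> D; 2 X -> J; Z + D -> E; Z <-> L

- the flasks put in order of share of D in all that became D or E or G, best first, at 8.0 h (south-west / north / south / north-east / west)
- the share of D in all that became D or E or G of the flask you put first, at 8.0 h
- the share of D in all that became D or E or G of the flask you put last, at 8.0 h

1. In a one-step world, D + Z → E with c_Z held steady, D decays pseudo-first-order, and its survival depends on c_Z and time through their product. So I follow c_Z, and I expect the share of D to fall along the time integral of c_Z.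

2. My raw dose is the Z charge times the time since mid-feed, in units of birch at 5.00 h. Birch at 3.00 h then stands at 0.564.

3. G was not read, so I take D/(D+E) as the birch share: 47.1% at the earlier reading and 33.2% at the later, both with the scatter of the readings. Assuming an exponential fall, the share drops at 0.803 per unit dose.

4. North-east has raw dose 0.782 and south-west 4.96, which gives shares of 39.6% and 1.38%.

5. The weak link is that the charge of Z does not stay: the adducts of X hold part of it, and Z <-> L stands among the reactions too, though my correction counts the adducts and leaves L out. In birch at 5.00 h, D plus twice E hold Z equal to 75.9% of the X charged. I count 0.5 of that as the average loss, so each flask's dose is scaled by 1 − 0.5·75.9%·(X charge)/(Z charge), relative to birch's factor of 0.833.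

6. This gives north-east 0.796, the corrected dose. West has 1.31, south 1.68, north 2.88 and south-west 5.66. The doses rise in that order , so that is my order, best first. I commit to 39.1% for north-east and 0.787% for south-west, the latter an extrapolation past the birch doses.

The forecast, reasoning that the “share depends on the Z exposure”, gives north-east > west > south > north > south-west, with 45% and 1%.

The flasks come out as north-east > west > south > north > south-west.

    Z + E ⇌ G (K = 18.0 L mol⁻¹, k = 0.00460 L mol⁻¹ s⁻¹)
    X + Z → D (k = 0.00250 L mol⁻¹ s⁻¹)
    2 X → J (k = 8.30 × 10⁻⁴ L mol⁻¹ s⁻¹)
    Z + D → E (k = 0.00600 L mol⁻¹ s⁻¹)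
    Z ⇌ L (K = 0.880, k = 6.50 × 10⁻⁵ s⁻¹)

North-east at dose 0.796 holds 36.6% where I reckoned 39.1%, and south-west at 5.66 holds 0.477% where I reckoned 0.787%. South with its feed stretched to 100 min has dose 1.59, for which the law gives 20.6%, and that flask holds 18.6%. In south-west, half of the making of D is done by 0.976 h and half of the loss of Z to L by 1.41 h, with Z at 84.1% of its charge when the feed ends. By 8.00 h, X is down to 0.605%, Z to 37.4% with L at 0.0487 M, and D stands at 0.433%.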